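The indenone is disconnected at the C3a–C4 bond of its benzo ring (ring B). In ring B the acyl group sits on C4, adjacent to ring-fusion atom C3a, and the methyl on C7, adjacent to C7a; unfolding the ring at C3a–C4 therefore gives an open-chain trienone with both groups already in place. A thermal disrotatory 6π electrocyclisation, followed in the same flask by MnO2 dehydrogenation, closes ring B and delivers the fully substituted arene in one operation. The precursor is trans-5-(guaiazulen-3-yl)-4-methylcyclopent-2-enone bearing a (2Z,4E)-7-methyl-6-oxoocta-2,4-dien-2-yl arm on C2. The azulene enters early as a carbon nucleophile, and the C2–C3 alkene of the indenone is introduced last.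

Key step: step 11

Remark: all chiral intermediates are racemic (one enantiomer drawn); the target has no stereocentre, so only the trans relationship of the two ring substituents is tracked, and 40% aqueous methylglyoxal serves as compound 1.

Step 1
Reactants: 1 methylglyoxal (2-oxopropanal); 2 2-(triphenylphosphoranylidene)propanal
Product: 3 (E)-2-methyl-4-oxopent-2-enal
Conditions: CH2Cl2/H2O, rt
Reagents that add atoms: none
Why: Wittig olefination in which the formyl-stabilised ylide attacks only the highly electrophilic aldehyde carbon of the α-ketoaldehyde, the ketone and the α-branched enal of the product being far less reactive; the alkene geometry is irrelevant because both alkene carbons become sp3 in step 2.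

Step 2
Reactants: 3 (E)-2-methyl-4-oxopent-2-enal; 4 guaiazulene
Product: 5 3-(guaiazulen-3-yl)-2-methyl-4-oxopentanal (racemic diastereomer mixture)
Conditions: (CF3)2CHOH, 0 °C to rt, Ar
Reagents that add atoms: none
Why: Friedel–Crafts-type conjugate addition in which C3 of guaiazulene, its only free nucleophilic five-ring position, attacks the unsubstituted alkene carbon β to the aldehyde (the stronger acceptor and the less hindered terminus), hydrogen-bond activation sufficing without a strong acid that would favour carbonyl condensation; the two new stereocentres form unselectively and are levelled in step 3.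

Step 3
Reactants: 5 3-(guaiazulen-3-yl)-2-methyl-4-oxopentanal
Product: 7 trans-5-(guaiazulen-3-yl)-4-methylcyclopent-2-en-1-one, via β-ketol 6 (not isolated)
Conditions: KOH (0.2 equiv), MeOH, 0 °C; pH 7 buffer quench
Reagents that add atoms: none
Why: Intramolecular aldol condensation in which only the methyl-ketone enolate can reach the aldehyde through a five-membered ring, E1cB loss of water gives the enone and the acidic C5–H equilibrates the azulenyl group trans to the C4 methyl; catalytic base at 0 °C is chosen so that the alkene should not migrate into conjugation with the azulene.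

Step 4
Reactants: 7 trans-5-(guaiazulen-3-yl)-4-methylcyclopent-2-en-1-one
Product: 8 trans-5-(guaiazulen-3-yl)-2-iodo-4-methylcyclopent-2-en-1-one
Conditions: I2, pyridine, CH2Cl2, 0 °C to rt, dark
Reagents that add atoms: iodine, II
Why: α-Iodination of an enone by the addition–elimination (Baylis–Hillman-type) pathway of conjugate addition of pyridine, iodination of the enolate and loss of pyridine; the azulene has both nucleophilic positions (C1 and C3) substituted and offers iodine no site for substitution.

Step 5
Reactants: 9 ethyl but-2-ynoate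
Product: 10 ethyl (Z)-3-iodobut-2-enoate
Conditions: NaI, AcOH, 115 °C
Reagents that add atoms: sodium iodide, [Na+].[I-]
Why: Hydroiodination of an ynoate by conjugate addition of iodide and anti protonation, which places iodine cis to the ester and thereby fixes the Z geometry of the later central triene alkene.

Step 6
Reactants: 10 ethyl (Z)-3-iodobut-2-enoate
Product: 11 ethyl (Z)-3-(trimethylstannyl)but-2-enoate
Conditions: Me3SnSnMe3, Pd(PPh3)4 (5 mol%), THF, 65 °C
Reagents that add atoms: hexamethylditin, C[Sn](C)(C)[Sn](C)(C)C
Why: Palladium-catalysed stannylation of an alkenyl iodide with a distannane (oxidative addition, tin–tin transmetalation, reductive elimination) proceeds with retention, and the Z ester is also the thermodynamically preferred isomer because tin lies cis to the carbonyl oxygen.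

Step 7
Reactants: 11 ethyl (Z)-3-(trimethylstannyl)but-2-enoate
Product: 12 (Z)-3-(trimethylstannyl)but-2-en-1-ol
Conditions: i-Bu2AlH (2.2 equiv), CH2Cl2, −78 °C; aq. sodium potassium tartrate
Reagents that add atoms: none
Why: Hydride reduction of an α,β-unsaturated ester to the allylic alcohol, to which the alkenylstannane is inert at low temperature.

Step 8
Reactants: 13 1-bromo-3-methylbutan-2-one
Product: 15 3-methyl-1-(triphenylphosphoranylidene)butan-2-one, via phosphonium bromide 14 (not isolated)
Conditions: PPh3, toluene, 60 °C; then aq. NaOH, CH2Cl2, rt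
Reagents that add atoms: triphenylphosphine, c1ccc(cc1)P(c1ccccc1)c1ccccc1
Why: SN2 quaternisation of the phosphine by a primary α-bromoketone followed by deprotonation of the acidic salt gives the keto-stabilised Wittig ylide.

Step 9
Reactants: 12 (Z)-3-(trimethylstannyl)but-2-en-1-ol; 15 3-methyl-1-(triphenylphosphoranylidene)butan-2-one
Product: 17 (4E,6Z)-2-methyl-7-(trimethylstannyl)octa-4,6-dien-3-one, via stannyl enal 16 (not isolated)
Conditions: activated MnO2 (10 equiv), CH2Cl2, 40 °C, dark
Reagents that add atoms: none
Why: Tandem allylic oxidation–Wittig olefination in which the Z enal is trapped as it forms, before it can isomerise, and the stabilised ylide should give the E enone.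

Step 10
Reactants: 8 trans-5-(guaiazulen-3-yl)-2-iodo-4-methylcyclopent-2-en-1-one; 17 (4E,6Z)-2-methyl-7-(trimethylstannyl)octa-4,6-dien-3-one
Product: 18 trans-5-(guaiazulen-3-yl)-4-methyl-2-[(2Z,4E)-7-methyl-6-oxoocta-2,4-dien-2-yl]cyclopent-2-en-1-one
Conditions: Pd2(dba)3 (5 mol%), AsPh3, CuI, NMP, rt, dark
Reagents that add atoms: none
Why: Stille coupling of an α-iodoenone with an alkenylstannane under copper-assisted conditions proceeds with retention at both carbons, so the Z tin-bearing alkene becomes the Z central alkene of the triene; the neutral room-temperature medium should leave the acidic ring hydrogens and the triene untouched.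

Step 11
Reactants: 18 trans-5-(guaiazulen-3-yl)-4-methyl-2-[(2Z,4E)-7-methyl-6-oxoocta-2,4-dien-2-yl]cyclopent-2-en-1-one
Product: 20 trans-2-(guaiazulen-3-yl)-3,7-dimethyl-4-(2-methylpropanoyl)indan-1-one, via dihydroindanone 19 (not isolated)
Conditions: toluene, 110 °C, Ar, dark; then activated MnO2, 60 °C
Reagents that add atoms: none
Why: The hexatriene made of the ring enone alkene and the two side-chain alkenes closes from its s-cis,s-cis conformer by a thermal 6π electrocyclisation that forms the C3a–C4 bond, and MnO2 then removes the hydrogens at C3a and C4 of cyclohexadiene 19 to give the arene. The closest known reaction type is benzannulation by electrocyclisation of a Z-hexatriene followed by dehydrogenation, helped here by the ketone on the second triene carbon, which lowers the barrier. Ring B closes in the thermally allowed disrotatory mode, which places the two new sp3 hydrogens cis. Both new centres are erased on aromatisation, so no new stereocentre survives and the trans C2/C3 relationship is carried through (C2 can re-equilibrate to trans). The step needs the Z central alkene, set in step 5 and kept through stannane 17, and the E acyl terminus, which leaves only hydrogen at the inside positions and shuts off oxa-6π closure; no [1,5]- or [1,7]-hydrogen shift can compete because the ring CH(Me) carbon is locked trans to the side chain across the ring alkene. MnO2 is chosen over quinone oxidants because those would abstract hydride from the azulene ring methyl or oxidise the electron-rich azulene.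

Step 12
Reactants: 20 trans-2-(guaiazulen-3-yl)-3,7-dimethyl-4-(2-methylpropanoyl)indan-1-one
Product: 22 2-(guaiazulen-3-yl)-3,7-dimethyl-4-(2-methylpropanoyl)-1H-inden-1-one (CNP0225119.0), via sulfilimine 21 (not isolated)
Conditions: LiN(SiMe3)2 (1.1 equiv), THF, −78 °C; then PhS(Cl)=N-t-Bu, −78 °C to rt
Reagents that add atoms: none
Why: Mukaiyama dehydrogenation in which the C2 enolate (the most acidic site, flanked by ketone and azulene) is sulfenylated on the face anti to the C3 methyl and the sulfilimine undergoes syn-elimination with the cis C3 hydrogen, giving the tetrasubstituted enone without an oxidant that could touch the azulene; both stereocentres disappear.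

Compound list
1 | methylglyoxal (2-oxopropanal) | CC(=O)C=O | starting material
2 | 2-(triphenylphosphoranylidene)propanal | CC(C=O)=P(c1ccccc1)(c1ccccc1)c1ccccc1 | starting material
3 | (E)-2-methyl-4-oxopent-2-enal | CC(=O)/C=C(\C)C=O | intermediate
4 | guaiazulene (1,4-dimethyl-7-isopropylazulene) | Cc1ccc2c(C)ccc(C(C)C)cc1-2 | starting material
5 | 3-(guaiazulen-3-yl)-2-methyl-4-oxopentanal (racemic, both diastereomers) | CC(=O)C(c1cc(C)c2cc(C(C)C)ccc(C)c1-2)C(C)C=O | intermediate
6 | 5-(guaiazulen-3-yl)-3-hydroxy-4-methylcyclopentan-1-one (β-ketol, diastereomer mixture, not isolated) | O=C1CC(O)C(C)C1c1cc(C)c2cc(C(C)C)ccc(C)c1-2 | intermediate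
7 | trans-5-(guaiazulen-3-yl)-4-methylcyclopent-2-en-1-one | O=C1[C@@H](c2cc(C)c3cc(C(C)C)ccc(C)c2-3)[C@H](C)C=C1 | intermediate
8 | trans-5-(guaiazulen-3-yl)-2-iodo-4-methylcyclopent-2-en-1-one | O=C1[C@@H](c2cc(C)c3cc(C(C)C)ccc(C)c2-3)[C@H](C)C=C1I | intermediate
9 | ethyl but-2-ynoate | CCOC(=O)C#CC | starting material
10 | ethyl (Z)-3-iodobut-2-enoate | CCOC(=O)/C=C(/C)I | intermediate
11 | ethyl (Z)-3-(trimethylstannyl)but-2-enoate | CCOC(=O)/C=C(/C)[Sn](C)(C)C | intermediate
12 | (Z)-3-(trimethylstannyl)but-2-en-1-ol | OC/C=C(/C)[Sn](C)(C)C | intermediate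
13 | 1-bromo-3-methylbutan-2-one | CC(C)C(=O)CBr | starting material
14 | (3-methyl-2-oxobutyl)triphenylphosphonium bromide (not isolated) | CC(C)C(=O)C[P+](c1ccccc1)(c1ccccc1)c1ccccc1.[Br-] | intermediate
15 | 3-methyl-1-(triphenylphosphoranylidene)butan-2-one | CC(C)C(=O)C=P(c1ccccc1)(c1ccccc1)c1ccccc1 | intermediate
16 | (Z)-3-(trimethylstannyl)but-2-enal (not isolated) | O=C/C=C(/C)[Sn](C)(C)C | intermediate
17 | (4E,6Z)-2-methyl-7-(trimethylstannyl)octa-4,6-dien-3-one | CC(C)C(=O)/C=C/C=C(/C)[Sn](C)(C)C | intermediate
18 | trans-5-(guaiazulen-3-yl)-4-methyl-2-[(2Z,4E)-7-methyl-6-oxoocta-2,4-dien-2-yl]cyclopent-2-en-1-one | O=C1[C@@H](c2cc(C)c3cc(C(C)C)ccc(C)c2-3)[C@H](C)C=C1/C(C)=C\C=C\C(=O)C(C)C | intermediate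
19 | 2-(guaiazulen-3-yl)-3,7-dimethyl-4-(2-methylpropanoyl)-2,3,3a,4-tetrahydro-1H-inden-1-one (2,3-trans, 3a,4-cis; one diastereomer drawn, not isolated) | O=C1[C@@H](c2cc(C)c3cc(C(C)C)ccc(C)c2-3)[C@H](C)[C@H]2[C@@H](C(=O)C(C)C)C=CC(C)=C12 | intermediate
20 | trans-2-(guaiazulen-3-yl)-3,7-dimethyl-4-(2-methylpropanoyl)indan-1-one | O=C1[C@@H](c2cc(C)c3cc(C(C)C)ccc(C)c2-3)[C@H](C)c2c(C(=O)C(C)C)ccc(C)c21 | intermediate
21 | 2-(N-tert-butyl-S-phenylsulfinimidoyl)-2-(guaiazulen-3-yl)-3,7-dimethyl-4-(2-methylpropanoyl)indan-1-one (sulfur cis to the C3 hydrogen, not isolated) | O=C1[C@@](c2cc(C)c3cc(C(C)C)ccc(C)c2-3)(S(=NC(C)(C)C)c2ccccc2)[C@H](C)c2c(C(=O)C(C)C)ccc(C)c21 | intermediate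
22 | 2-(guaiazulen-3-yl)-3,7-dimethyl-4-(2-methylpropanoyl)-1H-inden-1-one (CNP0225119.0) | CC1=C(c2cc(C)c3cc(C(C)C)ccc(C)c2-3)C(=O)c2c(C)ccc(C(=O)C(C)C)c21 | target

Total step count: 12. Longest linear sequence: 7 steps (1, 2, 3, 4, 10, 11, 12, or equally 5, 6, 7, 9, 10, 11, 12).

Steps most likely to fail

Step 11. Dehydrogenation of dihydroarene 19 may not be clean: electron transfer from the azulene to the oxidant, or reversion and hydrogen migration in 19, could erode the material before ring B becomes aromatic. The fallback makes aromatisation redox-neutral by putting a leaving group on the terminus that becomes C4.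
- It sets out from ylide 15, alcohol 12 and iodoenone 8.
- Chlorination of 15 with N-chlorosuccinimide and then K2CO3 should give 1-chloro-3-methyl-1-(triphenylphosphoranylidene)butan-2-one F1.
- MnO2 oxidation of 12 to enal 16 and Wittig reaction with F1 in warm toluene should give (4Z,6Z)-4-chloro-2-methyl-7-(trimethylstannyl)octa-4,6-dien-3-one F2; either geometry at the chloroalkene would serve.
- Stille coupling of F2 with 8 under the conditions of step 10 should give trans-2-[(2Z,4Z)-5-chloro-7-methyl-6-oxoocta-2,4-dien-2-yl]-5-(guaiazulen-3-yl)-4-methylcyclopent-2-en-1-one F3.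
- Heating F3 in toluene with 2,6-lutidine should bring about the same 6π closure to 4-chloro-2-(guaiazulen-3-yl)-3,7-dimethyl-4-(2-methylpropanoyl)-2,3,3a,4-tetrahydro-1H-inden-1-one F4, which loses HCl irreversibly and so reaches indanone 20 with no oxidant.

Step 3. Under base the ring alkene may migrate through the extended dienolate into conjugation with the azulene (the tetrasubstituted 2-aryl-3-methyl isomer), or dehydration of ketol 6 may stall. The fallback closes the ring by metathesis under neutral conditions.
- It sets out from guaiazulene 4, which under the conditions of step 2 should add to purchased ethyl (E)-3-methyl-4-oxobut-2-enoate to give ethyl 2-(guaiazulen-3-yl)-3-methyl-4-oxobutanoate F5.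
- Wittig methylenation with Ph3P=CH2 should give ethyl 2-(guaiazulen-3-yl)-3-methylpent-4-enoate F6.
- MeNHOMe·HCl with i-PrMgCl should convert the ester into 2-(guaiazulen-3-yl)-N-methoxy-N,3-dimethylpent-4-enamide F7.
- Vinylmagnesium bromide should then give 4-(guaiazulen-3-yl)-5-methylhepta-1,6-dien-3-one F8.
- Ring-closing metathesis with the second-generation Hoveyda–Grubbs catalyst in CH2Cl2 at 40 °C should return to enone 7. Any cis isomer epimerises at C5 on mild base treatment and serves equally, since both centres are erased in step 12.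

Step 10. Transmetalation of the α-branched, electron-poor alkenylstannane may be slower than cine substitution, protodestannylation or homocoupling. The fallback extends the chain after the coupling.
- Iodoenone 8 is coupled under the same catalyst system with the smaller, more electron-rich stannyl alcohol 12 to give trans-5-(guaiazulen-3-yl)-2-[(2Z)-4-hydroxybut-2-en-2-yl]-4-methylcyclopent-2-en-1-one F9.
- Tandem MnO2 oxidation–Wittig reaction of F9 with ylide 15 then passes through (2Z)-3-[trans-4-(guaiazulen-3-yl)-3-methyl-5-oxocyclopent-1-en-1-yl]but-2-enal F10, trapped as it forms, and returns to trienone 18.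

Further compounds
F1 | step 11 | 1-chloro-3-methyl-1-(triphenylphosphoranylidene)butan-2-one | CC(C)C(=O)C(Cl)=P(c1ccccc1)(c1ccccc1)c1ccccc1
F2 | step 11 | (4Z,6Z)-4-chloro-2-methyl-7-(trimethylstannyl)octa-4,6-dien-3-one | CC(C)C(=O)/C(Cl)=C/C=C(/C)[Sn](C)(C)C
F3 | step 11 | trans-2-[(2Z,4Z)-5-chloro-7-methyl-6-oxoocta-2,4-dien-2-yl]-5-(guaiazulen-3-yl)-4-methylcyclopent-2-en-1-one | O=C1[C@@H](c2cc(C)c3cc(C(C)C)ccc(C)c2-3)[C@H](C)C=C1/C(C)=C\C=C(Cl)\C(=O)C(C)C
F4 | step 11 | 4-chloro-2-(guaiazulen-3-yl)-3,7-dimethyl-4-(2-methylpropanoyl)-2,3,3a,4-tetrahydro-1H-inden-1-one | O=C1[C@@H](c2cc(C)c3cc(C(C)C)ccc(C)c2-3)[C@H](C)[C@H]2[C@@](Cl)(C(=O)C(C)C)C=CC(C)=C12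
F5 | step 3 | ethyl 2-(guaiazulen-3-yl)-3-methyl-4-oxobutanoate | CCOC(=O)C(c1cc(C)c2cc(C(C)C)ccc(C)c1-2)C(C)C=O
F6 | step 3 | ethyl 2-(guaiazulen-3-yl)-3-methylpent-4-enoate | CCOC(=O)C(c1cc(C)c2cc(C(C)C)ccc(C)c1-2)C(C)C=C
F7 | step 3 | 2-(guaiazulen-3-yl)-N-methoxy-N,3-dimethylpent-4-enamide | CON(C)C(=O)C(c1cc(C)c2cc(C(C)C)ccc(C)c1-2)C(C)C=C
F8 | step 3 | 4-(guaiazulen-3-yl)-5-methylhepta-1,6-dien-3-one | C=CC(=O)C(c1cc(C)c2cc(C(C)C)ccc(C)c1-2)C(C)C=C
F9 | step 10 | trans-5-(guaiazulen-3-yl)-2-[(2Z)-4-hydroxybut-2-en-2-yl]-4-methylcyclopent-2-en-1-one | O=C1[C@@H](c2cc(C)c3cc(C(C)C)ccc(C)c2-3)[C@H](C)C=C1/C(C)=C\CO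
F10 | step 10 | (2Z)-3-[trans-4-(guaiazulen-3-yl)-3-methyl-5-oxocyclopent-1-en-1-yl]but-2-enal | O=C1[C@@H](c2cc(C)c3cc(C(C)C)ccc(C)c2-3)[C@H](C)C=C1/C(C)=C\C=O
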